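1. Both new flasks are read at 15 min, so what I watch is how much starting material is gone by then.

the same everywhere: starting material 0.50 M; catalyst 0.43 mol%
- cedar: coupling partner 2.1 equiv; temperature −35 °C; run made earlier
- oak: coupling partner 2.9 equiv; temperature −24 °C; run made earlier
- elm: coupling partner 4.2 equiv; temperature −35 °C; run made earlier
- Tuesday's: coupling partner 2.00 equiv; at −40 °C throughout; time 15 min
- Friday's: coupling partner 4.00 equiv; at −20 °C until 5.0 min, from then on at −40 °C; time 15 min

- cedar (time / min: product / %, starting material / %): 3.00: 25, 75; 6.00: 42, 58; 12.0: 65, 36; 30.0: 88, 10
- oak (time / min: product / %, starting material / %): 4.00: 68, 32; 8.00: 87, 11; 12.0: 93, 5; 15.0: 95, 4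
- elm (time / min: product / %, starting material / %): 4.00: 53, 44; 10.0: 84, 16; 20.0: 96, 1; 30.0: 97, 1

(readings scatter by 1.5 percentage points)

- a reading or a percentage of product counts all its forms, free or not

1. the winner by amount of product, in percent of the starting material charged; "neither" if no more than 2 percentage points parts them (Tuesday's / Friday's / neither)
2. how much product is there at the end, in percent of the starting material charged: Tuesday's
3. how much product is there at the end, in percent of the starting material charged: Friday's

2. Coupling partner. By hand, at one temperature and catalyst loading, more partner means proportionally faster loss of [starting material]. [Coupling partner] falls during a run, so I replace its curve by its mean, which makes the loss pseudo-first-order. My rate number is ln(charged/left) per mean equivalent per minute. Cedar at 12.0 min gives 0.0478 min⁻¹, and elm at 10.0 min gives 0.0485 min⁻¹, about the same with twice the partner. I carry cedar's number forward.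

3. Temperature. Oak, warmer at −24 °C, reads 0.112 min⁻¹, faster than cedar at −35 °C, and this pair of readings gives an activation energy of 38.3 kJ mol⁻¹. That gives 0.0316 min⁻¹ at −40 °C and 0.151 min⁻¹ at −20 °C. Catalyst stays at 0.43 mol% in these runs, so these numbers hold for that loading.

4. Tuesday's. A first guess with the full charge leaves 38.8%, so the mean partner is 1.69 equivalents. That makes 0.803 turns: the turns are rate number times mean equivalents times time, and the fraction left is exp(−turns). So 44.8% is left and 55.2% is product. The exact curve leaves 45.2%, so the mean costs 0.40 percentage points.

5. Friday's. The warm leg gives 2.65 turns, leaving 7.04% at 5.0 min. The cold leg adds 0.970, fewer, leaving 2.67%. I expect 97.3% product, so Friday's wins.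

6. The forecast says Friday's, with 56% (50% to 62%) for Tuesday's and 95% (90% to 98%) for Friday's, since “doubling the equivalents doubles the rate”, and my Friday's figure stands above its figure.

7. The flasks give 56.1% for Tuesday's and 97.2% for Friday's, so Friday's wins.

    starting material + coupling partner + catalyst → catalyst + product (k = 2.40 M⁻² s⁻¹, Ea = 38.0 kJ mol⁻¹)
    crystals ⇌ product, rate k2*(cs2 - [product]) while solid is left; crystals form when [product] > cs2 (solubility = 0.200 M, k = 0.180 s⁻¹)
    (constants at −20 °C)

Tuesday's 43.9% left equals 0.823 turns, against my 0.803. Crystals stand at 15.9% in Tuesday's and 57.2% in Friday's, but they are counted in the product, and the saturation of product moves neither answer. A flask like Tuesday's at −65 °C has a rate number of 0.00294 min⁻¹, and so 0.0864 turns and 8.28% product by my reckoning. That flask gives 8.75% product, with 91% of the starting material still there.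

The runs come from a simulation for an exercise.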